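Slowness is where your hunch puts the target, in the flasks that creep, but before you trust it, stop counting what is made and count the fraction of starting material left: target is an intermediate, made and also consumed, as eta shows.

| flask | starting material | enzyme | remark | time |
|---|---|---|---|---|
| beta | 0.60 mM | 0.01 mol% | run made earlier |  |
| eta | 74 mM | 0.01 mol% | run made earlier |  |
| maple | 1.2 mM | 0.01 mol% |  | 12 h |
| larch | 3.0 mM | 0.01 mol% |  | 12 h |
| alder | 10 mM | 0.01 mol% |  | 12 h |
| cedar | 30 mM | 0.01 mol% |  | 12 h |
| elm | 100 mM | 0.01 mol% |  | 12 h |

| run | time / h | target / % |
|---|---|---|
| beta | 1.00 | 0 |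
| beta | 1.50 | 0.1 |
| beta | 2.50 | 1.1 |
| beta | 4.00 | 0 |
| beta | 8.00 | 0.9 |
| beta | 12.0 | 0.1 |
| eta | 0.833 | 14.5 |
| eta | 2.50 | 0 |
| eta | 4.00 | 0 |
| eta | 6.00 | 0 |
| eta | 10.0 | 0 |
| eta | 12.0 | 0 |

(each reading ± 1 percentage point)

- [target] at the end for maple, larch, alder, cedar, elm, in this order
- how the row runs (hardly changes / falls, then rises / falls all the way / rises, then falls / rises all the way)

- the numbers in the tables scatter with a standard deviation of 1 percentage point
- "hardly changes" means that all values lie within two and a half points (for a concentration: within two and a half percent of the largest)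

Read the target's mean life from eta, which reads 14.5% at 0.833 h and 0% at 2.50 h. Take "gone" as one standard deviation; target still being made in that interval slows the fall, so read the figure as an estimated ceiling, no sharper than that scatter. Call it the life ceiling:

life ceiling = (2.50 h − 0.833 h) / ln(14.5% / 1 percentage point) = 0.623 h

Now suppose the target lives briefly against the run, so that making and using balance (the steady-state approximation), and write:

target, as a fraction of the charge = fall of the fraction left per hour × mean life

Let the fraction left fall exponentially. The fall at the asked time is then highest in the flask with 36.8% left, which gives: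

ceiling on target = 0.623 h / (e × 12 h) = 1.91%

Commit to that ceiling, which for alder is 0.191 mM. Expect the row to rise and then fall: maple holds less charge than elm, and eta, with less charge than elm, already reads 0% at 2.50 h, earlier than the asked 12 h.

The forecast gives 0.014 mM, 0.2 mM, 3.6 mM, 0.17 mM and 0 mM, shaped rises, then falls, with the caution “The order is assumed, so the uncertainty is large.”, and its alder value stands above my ceiling.

The flasks give 0.00448 mM, 0.0123 mM, 0.00678 mM, 0.00115 mM and 1.13 × 10⁻⁴ mM, and the row rises, then falls.

    starting material + enzyme → target + enzyme, rate k1*[starting material]^1.5*[enzyme]/(1 + ([starting material]/Kh1)^1.5) (12.0 mM, k = 1.60 × 10⁵ M⁻¹·⁵ min⁻¹)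
    target → over-reaction product (k = 0.0940 min⁻¹)

In maple the target's half-life of 0.12 h is shorter than the 12 h of the run, its mean life of 0.177 h lies under the 0.623 h ceiling, and making over using stands at 0.992 at 12.0 h. Carry that mean life to larch, whose fraction left falls from 48.2% at 6.00 h to 27.7% at 12.0 h: the average fall over that stretch, times the mean life, gives 0.605% of the charge, and larch holds 0.408% at 12.0 h.

The earlier runs and the new flask were computed with constants of no real substance.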